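**Remark on the chemistry.** Ring A is numbered as in the target throughout: C1 carries the triene, C2 the methyl group, C3 and C5 are the tertiary carbinols, C4 and C6 the secondary ones. "RA" in names means the C1-linked ring A unit with the C2, C3 and C5 methyl groups and isopropylidene ketals across O3/O4 and O5/O6, configured as in 14. The C6 carbinol is assumed to be set in the aldol step 5, so no later oxidation–reduction at C6 is planned.

## Analysis of the target

Amaurone B joins a fully substituted cyclohexane (ring A) through an all-E 1,5-dimethylhexatriene to a 2-methoxy-3,5-dimethyl-4-pyranone. C1 (CH–triene) and C2 (CH–CH3) carry their carbon substituents cis on one face, while the oxygens on C3 (tertiary OH), C4 (OAc), C5 (tertiary OH) and C6 (OAc) all lie on the other face. Six contiguous stereocentres, two of them quaternary carbinols, therefore have to be set in one ring. The C6 oxygen is β to C1, so a C1 carbonyl compound can lose it by elimination; acetates can migrate; and the triene–pyrone is sensitive to strong acid, strong nucleophiles and light. The hard part is the contiguous cis oxygenation, which cannot come from epoxide opening because that gives trans diols. The feature used is that the C3 and C6 hydroxyls are 1,4-cis and flank the C4–C5 bond, so a C4=C5 alkene between them can be dihydroxylated from their face by an oxidant that they hold through hydrogen bonds. The C2 methyl group, axial in the preferred half-chair, covers the opposite face, so direction and shielding agree.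

## Retrosynthetic reasoning

The two acetyl C–O bonds of 29 are cut first, giving tetraol 28. Acetates β to C1 would not survive the basic condensation steps and could migrate or eliminate. In 28 only the C4 and C6 hydroxyls are secondary, so the last acylation needs no protecting group.

28 is masked as bis-acetonide 27. The all-cis pattern lets each tertiary hydroxyl share a dioxolane with its secondary neighbour, so two ketals cover four hydroxyls and come off together in mild aqueous acid.

In 27 the C=C bond next to the pyrone is cut, via acetate 26 and aldol 25, to dienal 19 and ethylpyranone 24. The ethyl CH2 of 24 is the only acidic position of the pyrone (vinylogous to the ring carbonyl), so this fragment needs no further functionalisation. Elimination from 26 is an E1cB process that gives the conjugated E alkene under thermodynamic control. The forward reactions must add the vinylogous enolate 1,2 to the dienal and dehydrate without touching C1.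

19 is cut at its two C=C bonds in turn, to enal 18 and then aldehyde 17. Both bonds are made with stabilised phosphorus ylides, which are neutral enough to leave the α-stereocentre and β-oxygen of 17 alone and which give E alkenes.

17 comes from alcohol 16 and silyl ether 15, and 15 from tetraol 14 by ketalisation. The primary position stays silylated until the ring hydroxyls are tied up, so that it cannot form a six-membered ketal with the C6 oxygen.

In 14 the C4–O and C5–O bonds are cut together, giving cyclohexenediol 12. This is the central disconnection: one suprafacial oxidation creates the secondary C4 and tertiary C5 carbinols, and the two hydroxyls already present decide the face. The forward reaction has to add both oxygens syn to the C3 and C6 hydroxyls.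

The C4=C5 bond of 12 is cut to diene 11. Ring-closing metathesis is chosen because the vinyl and isopropenyl groups of 11 pass unchanged through the earlier steps and the closure does not depend on the relative configuration at C1, C2, C3 and C6.

11 goes back through triol 10 to aldol lactone 9, and the C1–C6 bond of 9 is cut to vinyl lactone 7 and enal 8. The rigid five-membered lactone controls two centres here: its C4 methyl group sends the electrophile to the opposite face (ring C1), and its fixed enolate geometry gives the anti carbinol (ring C6) through a chair transition state. The lactone carbonyl is also the latent C1 hydroxymethyl group.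

7 is traced through aldehyde 6 to hydroxymethyl lactone 5. The bond between the acetate α-carbon and the CH(CH3) carbon of 5 is cut, via hydroxy ester 4, to epoxy alcohol 2 and ester 3. Backside opening converts the epoxide geometry into the C2/C3 relation of the target, with the C2 methyl and C3 hydroxyl on opposite faces. 2 is the asymmetric epoxidation product of allylic alcohol 1, the only place where a reagent introduces absolute configuration.

24 is cut at its methyl ether to hydroxypyranone 23, at the ring ester bond to triketo ester 22, and at the C4–C5 bond of 22 to keto ester 20 and amide 21.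

## Alternatives that were turned down

Alternative 1: The ring is cut at C1–C6 and C2–C3. A Diels–Alder reaction between the chiral butenolide A2 and the 1-methoxy-3-silyloxy diene A3, followed by acid, would give the cis-fused enone lactone A1.
- For it: the cis C1/C2 pair and the absolute configuration come from one auxiliary-controlled endo cycloaddition that also forms two ring bonds. On this point it is stronger than the chosen route, which needs an epoxidation, an epoxide opening and an aldol for the same centres.
- Against it: A1 carries only the C4 oxygen, as a ketone. The C3 tertiary carbinol, the C5 and C6 oxygens and the C4 configuration must all be added afterwards. The acetal carbon of A1 must be reduced to the C2 methyl group and the auxiliary removed. The all-cis tetraol would still need a syn-dioxygenation of the kind the chosen route uses.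
- Comparison: the chosen route spends more steps on C1/C2 but reaches a ring in which every remaining oxygen is placed by one directed step.

Alternative 2: The ring is cut at C1–C6. A Lewis-acid-promoted carbonyl-ene cyclisation of the open-chain aldehyde A5 would give cyclohexanol A4, forming C1–C6 and moving the alkene into the side chain.
- For it: C1, C6 and the (E)-trisubstituted side-chain alkene with its allylic oxygen arise in one step. The first olefination of the chosen route and its sensitive aldehyde 17 are avoided, so on side-chain economy this alternative is stronger.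
- Against it: A5 must already carry C2, C3, C4 and C5, two of them fully substituted ether carbons, built with acyclic stereocontrol. A 1,2-disubstituted alkene is a weak ene donor. The α-quaternary α-alkoxy aldehyde offers the Lewis acid several chelation sites and ionisable ketal and acetal groups. The chair needed places the C2 methyl group axial, so the C1/C6 outcome is not secure.
- Comparison: the chosen route sets the oxygen pattern on a preformed ring whose two faces are clearly differentiated, at the cost of handling aldehyde 17.

Alternative 3: The C3–O and C6–O bonds are cut. [4+2] addition of singlet oxygen to cyclohexadiene A7 would give endoperoxide A6, and O–O reduction would give diol 12, after which the same dihydroxylation would follow.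
- For it: the 1,4-cis relation of the C3 and C6 oxygens is guaranteed by the peroxide bridge. On this point it is stronger than the chosen route, which relies on aldol diastereoselection for C6.
- Against it: A7 is a cis-5,6-disubstituted 1,3-dimethylcyclohexa-1,3-diene that needs its own enantioselective synthesis and can undergo 1,5-hydrogen shifts. Its two vinylic methyl groups offer allylic hydrogens for the competing Schenck ene reaction. Facial control rests on two sp3 substituents, one of which is pseudo-equatorial and shields little.
- Comparison: this is another way into the same key step. The chosen sequence reaches 12 in eight steps from 1, with each centre set by a catalyst or by 1,2-induction in a five-membered ring.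

Key step: step 9

## Route

Step 1
Reactants: 1 (E)-2-methylbut-2-en-1-ol (tiglyl alcohol)
Product: 2 [(2S,3S)-2,3-dimethyloxiran-2-yl]methanol
Conditions: Ti(OiPr)4 (10 mol %), L-(+)-diethyl tartrate (12 mol %), t-BuOOH, 4 Å MS, CH2Cl2, −20 °C
Reagents that add atoms: tert-butyl hydroperoxide, CC(C)(C)OO
Why: Sharpless asymmetric epoxidation; with the L-(+)-tartrate the oxygen is delivered to the face of the (E)-allylic alcohol that gives the (2S,3S)-epoxide, which fixes the two carbons that become ring C2 and C3.

Step 2
Reactants: 2 [(2S,3S)-2,3-dimethyloxiran-2-yl]methanol; 3 tert-butyl acetate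
Product: 5 (4S,5R)-5-(hydroxymethyl)-4,5-dimethyloxolan-2-one, via hydroxy ester 4 (not isolated)
Conditions: 3 (3.3 equiv), LDA, THF, −78 °C; Et2AlCl; then 2, −78 → 0 °C; Rochelle salt (aq.); crude, TsOH·H2O (cat.), PhMe, 50 °C
Reagents that add atoms: none
Why: Epoxide opening by a diethylaluminium ester enolate (SN2 with inversion) at the CH(CH3) carbon, the fully substituted epoxide carbon being closed to backside attack, which sets ring C2. Acid then closes the five-membered lactone onto the tertiary hydroxyl, the ring size favoured over the six-membered lactone through the primary one.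

Step 3
Reactants: 5 (4S,5R)-5-(hydroxymethyl)-4,5-dimethyloxolan-2-one
Product: 6 (2R,3S)-2,3-dimethyl-5-oxooxolane-2-carbaldehyde
Conditions: Dess–Martin periodinane, NaHCO3, CH2Cl2, 0 °C → rt
Reagents that add atoms: none
Why: Dess–Martin oxidation of a primary alcohol; the aldehyde has no α-hydrogen and so cannot epimerise.

Step 4
Reactants: 6 (2R,3S)-2,3-dimethyl-5-oxooxolane-2-carbaldehyde
Product: 7 (4S,5S)-5-ethenyl-4,5-dimethyloxolan-2-one
Conditions: Ph3PCH3Br (1.3 equiv), KHMDS (1.2 equiv), THF, 0 °C; then 6, −78 → 0 °C
Reagents that add atoms: methylenetriphenylphosphorane (from methyltriphenylphosphonium bromide), C=P(c1ccccc1)(c1ccccc1)c1ccccc1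
Why: Wittig methylenation; the aldehyde is far more electrophilic than the lactone, and a slight deficit of base avoids lactone enolisation.

Step 5
Reactants: 7 (4S,5S)-5-ethenyl-4,5-dimethyloxolan-2-one; 8 methacrolein (2-methylprop-2-enal)
Product: 9 (3R,4S,5S)-5-ethenyl-3-[(1S)-1-hydroxy-2-methylprop-2-en-1-yl]-4,5-dimethyloxolan-2-one
Conditions: LDA (1.1 equiv), THF, −78 °C; then 8, −78 °C; NH4Cl (aq.) at −78 °C
Reagents that add atoms: none
Why: Lithium-enolate aldol addition, 1,2 to the enal; attack anti to the adjacent C4 methyl group of the lactone sets ring C1. The lactone enolate, E by ring constraint, should react through a Zimmerman–Traxler chair with the isopropenyl group equatorial to give the anti carbinol, which is the C6 configuration of the target.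

Step 6
Reactants: 9 (3R,4S,5S)-5-ethenyl-3-[(1S)-1-hydroxy-2-methylprop-2-en-1-yl]-4,5-dimethyloxolan-2-one
Product: 10 (3S,4S,5S,6S)-4-(hydroxymethyl)-2,5,6-trimethylocta-1,7-diene-3,6-diol
Conditions: LiAlH4, THF, 0 °C; Rochelle salt (aq.)
Reagents that add atoms: none
Why: Hydride reduction of the lactone to the diol; no stereocentre is touched and the isolated alkenes are inert.

Step 7
Reactants: 10 (3S,4S,5S,6S)-4-(hydroxymethyl)-2,5,6-trimethylocta-1,7-diene-3,6-diol
Product: 11 (3S,4S,5S,6S)-4-({[tert-butyl(dimethyl)silyl]oxy}methyl)-2,5,6-trimethylocta-1,7-diene-3,6-diol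
Conditions: TBSCl (1.05 equiv), imidazole, CH2Cl2, 0 °C
Reagents that add atoms: tert-butyldimethylsilyl chloride, CC(C)(C)[Si](C)(C)Cl
Why: Selective silylation of the primary hydroxyl over a secondary allylic and a tertiary one, on steric grounds.

Step 8
Reactants: 11 (3S,4S,5S,6S)-4-({[tert-butyl(dimethyl)silyl]oxy}methyl)-2,5,6-trimethylocta-1,7-diene-3,6-diol
Product: 12 (1R,4S,5S,6S)-5-({[tert-butyl(dimethyl)silyl]oxy}methyl)-1,3,6-trimethylcyclohex-2-ene-1,4-diol
Conditions: second-generation Grubbs catalyst (H2IMes)(PCy3)Cl2Ru=CHPh (5 mol %), CH2Cl2 (5 mM), 40 °C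
Reagents that add atoms: none
Why: Ring-closing metathesis of a 1,7-diene; the catalyst loads on the vinyl group and closes onto the isopropenyl group to give the trisubstituted C4=C5 cyclohexene with loss of ethene, free allylic hydroxyls being tolerated.

Step 9
Reactants: 12 (1R,4S,5S,6S)-5-({[tert-butyl(dimethyl)silyl]oxy}methyl)-1,3,6-trimethylcyclohex-2-ene-1,4-diol
Product: 14 (1R,2R,3S,4S,5S,6S)-5-({[tert-butyl(dimethyl)silyl]oxy}methyl)-1,3,6-trimethylcyclohexane-1,2,3,4-tetrol, via osmate ester chelate 13 (not isolated)
Conditions: OsO4 (1.05 equiv), TMEDA (1.1 equiv), CH2Cl2, −78 °C; then Na2SO3 (aq.), THF, 65 °C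
Reagents that add atoms: osmium tetroxide, O=[Os](=O)(=O)=O
Why: The bidentate diamine binds octavalent osmium and makes its oxo ligands strong hydrogen-bond acceptors, so the reagent is held by the pseudo-axial C3 hydroxyl and the C6 hydroxyl on the upper face and adds to C4=C5 by a concerted [3+2] cycloaddition from that face, giving the chelated hexavalent osmate ester 13, which sulfite cleaves to the diol. The closest known reaction type is the hydrogen-bond-directed syn-dihydroxylation of cyclic allylic alcohols with the OsO4–TMEDA complex. No ring of the target is closed; the only ring formed is the transient five-membered osmate ester, by suprafacial addition across the alkene. The new C4 (secondary) and C5 (tertiary) carbinol centres are both set by the face of addition and, being formed in one suprafacial event, are necessarily cis to each other. The selectivity needed is facial: hydrogen bonding to the two allylic hydroxyls brings the oxidant to their face, and the axial C2 methyl group of the preferred half-chair blocks the other face, so direction and sterics reinforce each other. Without the diamine, the usual preference of osmylation for the face anti to an allylic oxygen would compete, which is why the stoichiometric diamine complex in a non-coordinating solvent is used. The product has all four ring oxygens cis and only two of them secondary, which prepares the final selective acetylation.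

Step 10
Reactants: 14 (1R,2R,3S,4S,5S,6S)-5-({[tert-butyl(dimethyl)silyl]oxy}methyl)-1,3,6-trimethylcyclohexane-1,2,3,4-tetrol
Product: 15 1,2:3,4-bis-O-(propan-2-ylidene) derivative of 14 (dioxolanes across O3/O4 and O5/O6 of ring A, silyl ether kept)
Conditions: 2,2-dimethoxypropane, PPTS (cat.), acetone, rt
Reagents that add atoms: 2,2-dimethoxypropane, COC(C)(C)OC
Why: Acid-catalysed ketal exchange under equilibrating conditions; each tertiary hydroxyl pairs with its cis secondary neighbour in a cis-fused dioxolane, the arrangement that ties up all four hydroxyls, and the primary silyl ether survives the mild acid.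

Step 11
Reactants: 15 bis-acetonide silyl ether
Product: 16 RA–CH2OH (bis-acetonide primary alcohol)
Conditions: TBAF, THF, 0 °C → rt
Reagents that add atoms: none
Why: Fluoride cleavage of the silyl ether; the ketals are stable to fluoride and base.

Step 12
Reactants: 16 RA–CH2OH
Product: 17 RA–CHO (ring A C1-carbaldehyde, bis-acetonide)
Conditions: Dess–Martin periodinane, NaHCO3, CH2Cl2, 0 °C → rt
Reagents that add atoms: none
Why: Buffered Dess–Martin oxidation, near-neutral so that the α-stereocentre (C1) and the β-alkoxy group are not disturbed; the aldehyde is used at once.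

Step 13
Reactants: 17 RA–CHO
Product: 18 (2E)-2-methyl-3-(RA)prop-2-enal
Conditions: Ph3P=C(CH3)CHO (2 equiv), PhMe, 90 °C
Reagents that add atoms: 2-(triphenylphosphoranylidene)propanal, CC(C=O)=P(c1ccccc1)(c1ccccc1)c1ccccc1
Why: Wittig reaction of a stabilised ylide, E-selective and non-basic, so that C1 keeps its configuration and the C6 oxygen is not eliminated.

Step 14
Reactants: 18 (2E)-2-methyl-3-(RA)prop-2-enal
Product: 19 (2E,4E)-4-methyl-5-(RA)penta-2,4-dienal
Conditions: Ph3P=CHCHO (1.3 equiv), PhMe, 70 °C
Reagents that add atoms: (triphenylphosphoranylidene)acetaldehyde, O=CC=P(c1ccccc1)(c1ccccc1)c1ccccc1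
Why: Two-carbon Wittig homologation with the formyl-stabilised ylide; it gives the E alkene and is run with limited ylide to hold back a second homologation.

Step 15
Reactants: 20 ethyl 2-methyl-3-oxopentanoate; 21 N-methoxy-N-methylpropanamide
Product: 22 ethyl 2,4-dimethyl-3,5-dioxoheptanoate
Conditions: 20, NaH, THF, 0 °C; n-BuLi, 0 °C; then 21, 0 °C → rt; HCl (aq.)
Reagents that add atoms: none
Why: γ-Acylation of a β-keto ester dianion with a Weinreb amide; the stable tetrahedral intermediate prevents over-addition and proton quenching by the product.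

Step 16
Reactants: 22 ethyl 2,4-dimethyl-3,5-dioxoheptanoate
Product: 23 6-ethyl-4-hydroxy-3,5-dimethyl-2H-pyran-2-one
Conditions: DBU, PhMe, 110 °C
Reagents that add atoms: none
Why: Base-mediated lactonisation of the triketo ester: the enol oxygen of the terminal ketone attacks the ester and ethanol is lost.

Step 17
Reactants: 23 6-ethyl-4-hydroxy-3,5-dimethyl-2H-pyran-2-one
Product: 24 6-ethyl-2-methoxy-3,5-dimethyl-4H-pyran-4-one
Conditions: MeOTf, CH2Cl2, rt; NaHCO3 (aq.)
Reagents that add atoms: methyl trifluoromethanesulfonate, COS(=O)(=O)C(F)(F)F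
Why: O-Methylation of the neutral hydroxypyranone with a hard methylating agent; the lactone carbonyl oxygen is the most nucleophilic site, and loss of the 4-OH proton from the pyrylium ion gives the 2-methoxy-4-pyranone.

Step 18
Reactants: 19 (2E,4E)-4-methyl-5-(RA)penta-2,4-dienal; 24 6-ethyl-2-methoxy-3,5-dimethyl-4H-pyran-4-one
Product: 25 6-[(4E,6E)-3-hydroxy-6-methyl-7-(RA)hepta-4,6-dien-2-yl]-2-methoxy-3,5-dimethyl-4H-pyran-4-one (diastereomers at the two new chain carbons)
Conditions: 24 (1.3 equiv), LiHMDS, THF, −78 °C; then 19, −78 °C; NH4Cl (aq.)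
Reagents that add atoms: none
Why: Vinylogous aldol addition: the ethyl CH2 is the only acidic position of the pyranone, and its lithium dienolate adds 1,2 to the aldehyde at low temperature. The two new centres are removed in the next step, so their configuration is irrelevant.

Step 19
Reactants: 25 aldol adduct
Product: 27 2-methoxy-3,5-dimethyl-6-[(2E,4E,6E)-6-methyl-7-(RA)hepta-2,4,6-trien-2-yl]-4H-pyran-4-one, via aldol acetate 26 (not isolated)
Conditions: Ac2O, Et3N, DMAP (cat.), CH2Cl2, 0 °C → rt; then DBU, rt → 40 °C
Reagents that add atoms: none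
Why: Acetylation of the only free hydroxyl followed by E1cB elimination through the pyranone-stabilised carbanion; the conjugated (E)-trisubstituted alkene is the thermodynamic product.

Step 20
Reactants: 27 bis-acetonide triene
Product: 28 de-O-acetyl amaurone B (ring A 3,4,5,6-tetraol)
Conditions: AcOH/H2O (4:1), 50 °C
Reagents that add atoms: none
Why: Mild acid hydrolysis of both isopropylidene ketals; the methoxypyranone and the electron-poor triene should tolerate aqueous acetic acid.

Step 21
Reactants: 28 de-O-acetyl amaurone B
Product: 29 amaurone B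
Conditions: Ac2O, pyridine, DMAP (cat.), CH2Cl2, 0 °C → rt
Reagents that add atoms: acetic anhydride, CC(=O)OC(C)=O
Why: Acetylation of the two secondary hydroxyls (C4, C6); the tertiary C3 and C5 hydroxyls are far slower and stay free.

## Compound list

1 | (E)-2-methylbut-2-en-1-ol (tiglyl alcohol) | C/C=C(\C)CO | starting material
2 | [(2S,3S)-2,3-dimethyloxiran-2-yl]methanol | OC[C@]1(C)O[C@H]1C | intermediate
3 | tert-butyl acetate | CC(=O)OC(C)(C)C | starting material
4 | tert-butyl (3S,4R)-4,5-dihydroxy-3,4-dimethylpentanoate | CC(C)(C)OC(=O)C[C@H](C)[C@@](C)(O)CO | intermediate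
5 | (4S,5R)-5-(hydroxymethyl)-4,5-dimethyloxolan-2-one | O=C1C[C@H](C)[C@](C)(CO)O1 | intermediate
6 | (2R,3S)-2,3-dimethyl-5-oxooxolane-2-carbaldehyde | O=C1C[C@H](C)[C@](C)(C=O)O1 | intermediate
7 | (4S,5S)-5-ethenyl-4,5-dimethyloxolan-2-one | O=C1C[C@H](C)[C@](C)(C=C)O1 | intermediate
8 | methacrolein | CC(=C)C=O | starting material
9 | (3R,4S,5S)-5-ethenyl-3-[(1S)-1-hydroxy-2-methylprop-2-en-1-yl]-4,5-dimethyloxolan-2-one | O=C1[C@@H]([C@H](O)C(C)=C)[C@H](C)[C@](C)(C=C)O1 | intermediate
10 | (3S,4S,5S,6S)-4-(hydroxymethyl)-2,5,6-trimethylocta-1,7-diene-3,6-diol | OC[C@@H]([C@H](O)C(C)=C)[C@H](C)[C@@](C)(O)C=C | intermediate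
11 | (3S,4S,5S,6S)-4-({[tert-butyl(dimethyl)silyl]oxy}methyl)-2,5,6-trimethylocta-1,7-diene-3,6-diol | CC(C)(C)[Si](C)(C)OC[C@@H]([C@H](O)C(C)=C)[C@H](C)[C@@](C)(O)C=C | intermediate
12 | (1R,4S,5S,6S)-5-({[tert-butyl(dimethyl)silyl]oxy}methyl)-1,3,6-trimethylcyclohex-2-ene-1,4-diol | CC(C)(C)[Si](C)(C)OC[C@@H]1[C@H](C)[C@@](C)(O)C=C(C)[C@H]1O | intermediate
13 | osmate ester chelate: C4,C5-O,O-dioxo-osmium ester of 14 with TMEDA on osmium | CC(C)(C)[Si](C)(C)OC[C@@H]1[C@H](C)[C@@](C)(O)[C@H]2O[Os-2]3(=O)(=O)(O[C@@]2(C)[C@H]1O)[N+](C)(C)CC[N+]3(C)C | intermediate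
14 | (1R,2R,3S,4S,5S,6S)-5-({[tert-butyl(dimethyl)silyl]oxy}methyl)-1,3,6-trimethylcyclohexane-1,2,3,4-tetrol | CC(C)(C)[Si](C)(C)OC[C@@H]1[C@H](C)[C@@](C)(O)[C@@H](O)[C@@](C)(O)[C@H]1O | intermediate
15 | 1,2:3,4-bis-O-(propan-2-ylidene) derivative of 14 | CC(C)(C)[Si](C)(C)OC[C@@H]1[C@H](C)[C@@]2(C)OC(C)(C)O[C@H]2[C@@]3(C)OC(C)(C)O[C@@H]13 | intermediate
16 | RA–CH2OH, bis-acetonide primary alcohol | OC[C@@H]1[C@H](C)[C@@]2(C)OC(C)(C)O[C@H]2[C@@]3(C)OC(C)(C)O[C@@H]13 | intermediate
17 | RA–CHO, bis-acetonide C1-carbaldehyde | O=C[C@@H]1[C@H](C)[C@@]2(C)OC(C)(C)O[C@H]2[C@@]3(C)OC(C)(C)O[C@@H]13 | intermediate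
18 | (2E)-2-methyl-3-(RA)prop-2-enal | O=C/C(C)=C/[C@@H]1[C@H](C)[C@@]2(C)OC(C)(C)O[C@H]2[C@@]3(C)OC(C)(C)O[C@@H]13 | intermediate
19 | (2E,4E)-4-methyl-5-(RA)penta-2,4-dienal | O=C/C=C/C(C)=C/[C@@H]1[C@H](C)[C@@]2(C)OC(C)(C)O[C@H]2[C@@]3(C)OC(C)(C)O[C@@H]13 | intermediate
20 | ethyl 2-methyl-3-oxopentanoate | CCC(=O)C(C)C(=O)OCC | starting material
21 | N-methoxy-N-methylpropanamide | CCC(=O)N(C)OC | starting material
22 | ethyl 2,4-dimethyl-3,5-dioxoheptanoate | CCC(=O)C(C)C(=O)C(C)C(=O)OCC | intermediate
23 | 6-ethyl-4-hydroxy-3,5-dimethyl-2H-pyran-2-one | CCc1oc(=O)c(C)c(O)c1C | intermediate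
24 | 6-ethyl-2-methoxy-3,5-dimethyl-4H-pyran-4-one | CCc1oc(OC)c(C)c(=O)c1C | intermediate
25 | 6-[(4E,6E)-3-hydroxy-6-methyl-7-(RA)hepta-4,6-dien-2-yl]-2-methoxy-3,5-dimethyl-4H-pyran-4-one, diastereomers at chain C2 and C3 | COc1oc(C(C)C(O)/C=C/C(C)=C/[C@@H]2[C@H](C)[C@@]3(C)OC(C)(C)O[C@H]3[C@@]4(C)OC(C)(C)O[C@@H]24)c(C)c(=O)c1C | intermediate
26 | acetate of 25 | COc1oc(C(C)C(OC(C)=O)/C=C/C(C)=C/[C@@H]2[C@H](C)[C@@]3(C)OC(C)(C)O[C@H]3[C@@]4(C)OC(C)(C)O[C@@H]24)c(C)c(=O)c1C | intermediate
27 | 2-methoxy-3,5-dimethyl-6-[(2E,4E,6E)-6-methyl-7-(RA)hepta-2,4,6-trien-2-yl]-4H-pyran-4-one | COc1oc(/C(C)=C/C=C/C(C)=C/[C@@H]2[C@H](C)[C@@]3(C)OC(C)(C)O[C@H]3[C@@]4(C)OC(C)(C)O[C@@H]24)c(C)c(=O)c1C | intermediate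
28 | de-O-acetyl amaurone B (ring A 3,4,5,6-tetraol) | COc1oc(/C(C)=C/C=C/C(C)=C/[C@@H]2[C@H](C)[C@@](C)(O)[C@@H](O)[C@@](C)(O)[C@H]2O)c(C)c(=O)c1C | intermediate
29 | amaurone B | COc1oc(/C(C)=C/C=C/C(C)=C/[C@@H]2[C@H](C)[C@@](C)(O)[C@@H](OC(C)=O)[C@@](C)(O)[C@H]2OC(C)=O)c(C)c(=O)c1C | target

## Step count and least certain steps

Total: 21 steps. Longest linear sequence: 18 steps (steps 1–14 and 18–21, from 1 to 29); steps 15–17 make the pyranone 24 in parallel.

**Step 9 (key step).** The likeliest problems are slow osmylation of a trisubstituted alkene next to a quaternary carbon and incomplete release of the tetraol from the chelated osmate ester. Leakage of the oxidant to the lower face is less likely because direction and sterics agree. The fallback sets out from 12 and comes back at 14, and replaces the osmylation by two hydroxyl-directed epoxidations. VO(acac)2 and t-BuOOH should give the upper-face C4–C5 epoxide F1. Et2Al(TMP) would isomerise F1, by removal of a C5-methyl hydrogen syn to the epoxide oxygen, to the exocyclic allylic alcohol F2, which keeps the C4–O bond and its configuration. A second VO(acac)2/t-BuOOH epoxidation, directed by the C4 and C6 hydroxyls, would give the spiro-epoxide F3 with oxygen on the upper face, and LiAlH4 would open F3 at its CH2 terminus to give 14.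

**Step 2.** Low reactivity of the trisubstituted epoxide toward the ester enolate, or attack guided by the Lewis acid toward the fully substituted carbon, may erode yield and regiochemistry. The fallback sets out from 2 and comes back at 5, using a soft stabilised carbanion. Benzylation (NaH, BnBr) gives the benzyl ether F4. Sodium diethyl malonate in refluxing ethanol opens F4 at the CH(CH3) carbon, and the tertiary alkoxide closes onto one ester to give the carbethoxy lactone F5. Krapcho dealkoxycarbonylation (NaCl, wet DMSO, 150 °C) gives the benzyloxymethyl lactone F6, and hydrogenolysis (H2, Pd/C) gives 5.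

**Step 5.** Competition of boat or open transition states with the chair may lower the diastereoselection at the carbinol carbon (ring C6); attack anti to the lactone methyl group is the safer element. The fallback sets out from 7 and comes back at 12, and corrects C6 by SN2 inversion on the ring. The syn aldol epimer F7 is taken through the conditions of steps 6–8 as the epimeric triol F8, silyl ether F9 and cyclohexenediol F10, the last being separable from 12 by chromatography. F10 is inverted at C6 by a Mitsunobu reaction (4-nitrobenzoic acid, PPh3, DIAD) to the 4-nitrobenzoate F11, and methanolysis (K2CO3, MeOH) gives 12.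

**Step 14.** The product dienal is a less hindered electrophile than the α-methyl enal, so a second homologation can run ahead. The fallback sets out from 18 and comes back at 19. A Horner–Wadsworth–Emmons reaction with triethyl phosphonoacetate (NaH, THF) gives the dienoate F12, which cannot react further. DIBAL-H reduction gives the dienol F13, and MnO2 oxidises it to 19.

**Step 19.** Ionisation of the dienylic acetate with allylic transposition, or scrambling of the central alkene geometry, may accompany the elimination. The fallback sets out from 19 and 24 and comes back at 27, replacing the aldol–elimination by an olefination. Deprotonation of 24 (LiHMDS, 2 equiv) and trapping with diethyl chlorophosphate gives the α-phosphonate F14. Horner–Wadsworth–Emmons reaction of its lithium anion with 19 (THF, −78 °C → rt) forms the (E)-trisubstituted alkene of 27 directly.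

## Further compounds

F1 | step 9 | upper-face C4–C5 epoxide of 12 | CC(C)(C)[Si](C)(C)OC[C@@H]1[C@H](C)[C@@](C)(O)[C@H]2O[C@@]2(C)[C@H]1O
F2 | step 9 | exocyclic allylic alcohol (C5 methylidene, C3,C4,C6-triol, silyl ether) | CC(C)(C)[Si](C)(C)OC[C@@H]1[C@H](C)[C@@](C)(O)[C@@H](O)C(=C)[C@H]1O
F3 | step 9 | spiro-epoxide at C5 (oxygen on the upper face) | CC(C)(C)[Si](C)(C)OC[C@@H]1[C@H](C)[C@@](C)(O)[C@@H](O)[C@@]2(OC2)[C@H]1O
F4 | step 2 | (2S,3S)-2-[(benzyloxy)methyl]-2,3-dimethyloxirane | c1ccccc1COC[C@]2(C)O[C@H]2C
F5 | step 2 | ethyl (4S,5R)-5-[(benzyloxy)methyl]-4,5-dimethyl-2-oxooxolane-3-carboxylate (C3 epimers) | O=C1C(C(=O)OCC)[C@H](C)[C@](C)(COCc2ccccc2)O1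
F6 | step 2 | (4S,5R)-5-[(benzyloxy)methyl]-4,5-dimethyloxolan-2-one | O=C1C[C@H](C)[C@](C)(COCc2ccccc2)O1
F7 | step 5 | (3R,4S,5S)-5-ethenyl-3-[(1R)-1-hydroxy-2-methylprop-2-en-1-yl]-4,5-dimethyloxolan-2-one | O=C1[C@@H]([C@@H](O)C(C)=C)[C@H](C)[C@](C)(C=C)O1
F8 | step 5 | C3 epimer of 10 | OC[C@@H]([C@@H](O)C(C)=C)[C@H](C)[C@@](C)(O)C=C
F9 | step 5 | C3 epimer of 11 | CC(C)(C)[Si](C)(C)OC[C@@H]([C@@H](O)C(C)=C)[C@H](C)[C@@](C)(O)C=C
F10 | step 5 | ring C6 epimer of 12 | CC(C)(C)[Si](C)(C)OC[C@@H]1[C@H](C)[C@@](C)(O)C=C(C)[C@@H]1O
F11 | step 5 | C6 4-nitrobenzoate of 12 | CC(C)(C)[Si](C)(C)OC[C@@H]1[C@H](C)[C@@](C)(O)C=C(C)[C@H]1OC(=O)c1ccc(cc1)[N+](=O)[O-]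
F12 | step 14 | ethyl (2E,4E)-4-methyl-5-(RA)penta-2,4-dienoate | CCOC(=O)/C=C/C(C)=C/[C@@H]1[C@H](C)[C@@]2(C)OC(C)(C)O[C@H]2[C@@]3(C)OC(C)(C)O[C@@H]13
F13 | step 14 | (2E,4E)-4-methyl-5-(RA)penta-2,4-dien-1-ol | OC/C=C/C(C)=C/[C@@H]1[C@H](C)[C@@]2(C)OC(C)(C)O[C@H]2[C@@]3(C)OC(C)(C)O[C@@H]13
F14 | step 19 | diethyl [1-(6-methoxy-3,5-dimethyl-4-oxo-4H-pyran-2-yl)ethyl]phosphonate | CCOP(=O)(OCC)C(C)c1oc(OC)c(C)c(=O)c1C
A1 | alternative 1 | cis-fused cyclohexenone lactone with the menthyloxy acetal | O=C1O[C@@H](O[C@@H]3C[C@H](C)CC[C@H]3C(C)C)[C@H]2[C@@H]1C=C(C)C(=O)[C@H]2C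
A2 | alternative 1 | (5R)-5-{[(1R,2S,5R)-5-methyl-2-(propan-2-yl)cyclohexyl]oxy}furan-2(5H)-one | O=C1O[C@@H](O[C@@H]2C[C@H](C)CC[C@H]2C(C)C)C=C1
A3 | alternative 1 | (1E,3Z)-1-methoxy-2-methyl-3-(trimethylsilyloxy)penta-1,3-diene | CO/C=C(C)/C(O[Si](C)(C)C)=C/C
A4 | alternative 2 | trans-2-alkenylcyclohexanol from the ene cyclisation | CC(C)(C)[Si](C)(C)OC/C(C)=C/[C@@H]1[C@H](C)[C@@]2(C)OC(C)(C)O[C@H]2[C@@](C)(OCOC)[C@H]1O
A5 | alternative 2 | open-chain C6 aldehyde with the C3/C4 acetonide, C5 methoxymethyl ether and (E)-alkene | O=C[C@](C)(OCOC)[C@@H]1OC(C)(C)O[C@]1(C)[C@@H](C)/C=C/C(C)CO[Si](C)(C)C(C)(C)C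
A6 | alternative 3 | bicyclic endoperoxide (2,3-dioxabicyclo[2.2.2]oct-5-ene) | CC(C)(C)[Si](C)(C)OC[C@@H]1[C@H](C)[C@@]2(C)OO[C@@H]1C(C)=C2
A7 | alternative 3 | cis-5,6-disubstituted 1,3-dimethylcyclohexa-1,3-diene | CC(C)(C)[Si](C)(C)OC[C@@H]1[C@H](C)C(C)=CC(C)=C1
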